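## Retrosynthetic overview

1. 16-epi-Luffarin L ⇐ (desilylation) bis-silyl butenolide ⇐ (one flask: O–C16 ring closure, then loss of the C17 oxygen) acyclic (16S,17S)-epoxy tert-butyl ester.
2. Key disconnection: the ring O–C16 bond of the butenolide. The C19 ester oxygen opens a C16–C17 epoxide at C16 with inversion (five-membered ring), and the former epoxide oxygen on C17 then leaves by E1cB to give the ring C17=C18 bond.
3. Enabling feature: ring carbons C16 and C17 plus the hydroxymethyl carbon C25 on C17 are, one oxidation level down, a 2-substituted allylic alcohol whose alkene C16=C17 lies β,γ to the C19 carboxyl. The free C25–OH lets a tartrate-controlled epoxidation pick this one alkene out of three and fix C16, the carboxyl oxygen reaches C16 through a five-membered ring, and the C17 oxygen ends up β to the lactone C=O.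
4. Epoxide precursor ⇐ ester reduction ⇐ E-alkylidene succinate (Wittig at C16=C17) ⇐ Z-C13=C14 by Wittig olefination of an α-silyloxy ketone ⇐ methyl ketone from (−)-sclareol.
5. Ring order: rings A and B (C5, C10) are taken intact from sclareol (only the C8=C9 alkene is introduced); the butenolide is the only ring formed, and it is closed last.

Key step: step 13

Remark: atoms are numbered as in the luffarin skeleton (C8=C9 ring alkene; C13=C14 side-chain alkene carrying C24H2OH; C16 lactone CH–O; C17 ring carbon carrying C25H2OH; C18 ring CH; C19 lactone C=O), the target SMILES corresponds to 16R, and Dr stands for the (4aS,8aS)-2,5,5,8a-tetramethyl-3,4,4a,5,6,7,8,8a-octahydronaphthalen-1-yl group.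

## Route

Step 1
Reactants: 1 (−)-sclareol
Product: 2 4-[(1R,2R,4aS,8aS)-2-hydroxy-2,5,5,8a-tetramethyldecahydronaphthalen-1-yl]butan-2-one
Conditions: KMnO4, acetone–H2O, 0 °C to rt
Reagents that add atoms: none
Why: Permanganate dihydroxylates the terminal vinyl group and degrades the resulting triol (glycol cleavage, oxidative decarboxylation) down to the C13 methyl ketone, a classical degradation of this tertiary vinyl carbinol that leaves the C8 alcohol and the ring stereocenters untouched.

Step 2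
Reactants: 2 hydroxy ketone
Product: 3 4-Dr-butan-2-one
Conditions: I2 (cat.), benzene, reflux
Reagents that add atoms: none
Why: HI generated from iodine promotes E1 dehydration of the tertiary C8 alcohol under equilibrating conditions, so the thermodynamically preferred tetrasubstituted C8=C9 alkene should dominate (any cyclic enol ether formed from the hydroxy ketone re-opens under the same conditions) and C9 stops being a stereocenter.

Step 3
Reactants: 3 methyl ketone
Product: 5 1-hydroxy-4-Dr-butan-2-one, via potassium enolate 4 (not isolated)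
Conditions: KN(SiMe3)2, THF, −78 °C; then 2-(phenylsulfonyl)-3-phenyloxaziridine, −78 °C; aq. NH4Cl
Reagents that add atoms: 2-(phenylsulfonyl)-3-phenyloxaziridine O=S(=O)(c1ccccc1)N1OC1c1ccccc1
Why: The hindered amide base removes a methyl proton under kinetic control and the terminal enolate is hydroxylated by the N-sulfonyloxaziridine (enolate oxidation), a reagent that does not attack the isolated tetrasubstituted alkene.

Step 4
Reactants: 5 α-hydroxy ketone
Product: 6 1-[(tert-butyldiphenylsilyl)oxy]-4-Dr-butan-2-one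
Conditions: tBuPh2SiCl, imidazole, DMF, 0 °C to rt
Reagents that add atoms: tert-butyl(chloro)diphenylsilane CC(C)(C)[Si](Cl)(c1ccccc1)c1ccccc1
Why: Standard silylation of a primary alcohol; the acid-stable TBDPS ether is chosen so that a TBS ether can later be removed in its presence.

Step 5
Reactants: 7 (3-bromopropoxy)(tert-butyl)dimethylsilane; 8 triphenylphosphine
Product: 9 {3-[(tert-butyldimethylsilyl)oxy]propyl}triphenylphosphonium bromide
Conditions: MeCN, reflux
Reagents that add atoms: none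
Why: SN2 quaternization of triphenylphosphine by a primary bromide.

Step 6
Reactants: 6 α-silyloxy ketone; 9 phosphonium bromide
Product: 11 (Z)-1-[(tert-butyldimethylsilyl)oxy]-4-{[(tert-butyldiphenylsilyl)oxy]methyl}-6-Dr-hex-3-ene, via ylide 10 (not isolated)
Conditions: 9, KN(SiMe3)2, THF, −78 to 0 °C; then 6, −78 °C to rt
Reagents that add atoms: none
Why: Wittig olefination of an α-alkoxy ketone with a salt-free non-stabilized ylide is known to place the ylide-derived chain cis to the oxygenated CH2 group, so the Z-trisubstituted C13=C14 alkene (C24 cis to C15) should result.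

Step 7
Reactants: 11 bis-silyl ether
Product: 12 (Z)-4-{[(tert-butyldiphenylsilyl)oxy]methyl}-6-Dr-hex-3-en-1-ol
Conditions: PPTS (cat.), EtOH, rt
Reagents that add atoms: none
Why: Mild acid-catalyzed ethanolysis cleaves the primary TBS ether much faster than the primary TBDPS ether.

Step 8
Reactants: 13 methyl (triphenylphosphoranylidene)acetate; 14 tert-butyl bromoacetate
Product: 16 4-tert-butyl 1-methyl 2-(triphenylphosphoranylidene)butanedioate, via phosphonium bromide 15 (not isolated)
Conditions: toluene, 80 °C; then 1 M NaOH, CH2Cl2, 0 °C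
Reagents that add atoms: none
Why: C-alkylation of the stabilized ylide by the α-bromo ester, then deprotonation of the acidic P–CH(CO2Me) proton, gives the ester-stabilized ylide with the two carboxyls already differentiated.

Step 9
Reactants: 12 homoallylic alcohol; 16 stabilized ylide
Product: 18 4-tert-butyl 1-methyl (2E)-2-[(3Z)-4-{[(tert-butyldiphenylsilyl)oxy]methyl}-6-Dr-hex-3-en-1-ylidene]butanedioate, via aldehyde 17 (not isolated)
Conditions: Dess–Martin periodinane, NaHCO3, CH2Cl2, 0 °C to rt; then 16, rt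
Reagents that add atoms: none
Why: Dess–Martin oxidation gives the β,γ-unsaturated aldehyde, which is trapped in the same flask under neutral conditions by the α-substituted stabilized ylide; such Wittig reactions give the E-alkylidene succinate (chain trans to CO2Me), which fixes the C16=C17 geometry needed later.

Step 10
Reactants: 18 alkylidene succinate
Product: 19 tert-butyl (3E,6Z)-7-{[(tert-butyldiphenylsilyl)oxy]methyl}-3-(hydroxymethyl)-9-Dr-nona-3,6-dienoate
Conditions: iBu2AlH (2.2 equiv), CH2Cl2, −78 °C; aq. potassium sodium tartrate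
Reagents that add atoms: none
Why: At −78 °C the aluminium hydride should reduce the unhindered methyl ester to the allylic alcohol (1,2-reduction) while the hindered tert-butyl ester is left intact.

Step 11
Reactants: 19 allylic alcohol
Product: 20 tert-butyl 2-[(2S,3S)-3-[(2Z)-3-{[(tert-butyldiphenylsilyl)oxy]methyl}-5-Dr-pent-2-en-1-yl]-2-(hydroxymethyl)oxiran-2-yl]acetate
Conditions: Ti(OiPr)4 (10 mol %), L-(+)-diisopropyl tartrate (12 mol %), tBuOOH, 4 Å molecular sieves, CH2Cl2, −20 °C
Reagents that add atoms: tert-butyl hydroperoxide CC(C)(C)OO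
Why: Sharpless asymmetric epoxidation is directed by the free C25 hydroxyl, so of the three alkenes only C16=C17 should react, and for this E-2,3-disubstituted allylic alcohol the L-(+)-tartrate delivers oxygen to the face that gives the (2S,3S)-oxirane (16S,17S) under reagent control.

Step 12
Reactants: 20 epoxy alcohol
Product: 21 tert-butyl 2-[(2S,3S)-2-{[(tert-butyldiphenylsilyl)oxy]methyl}-3-[(2Z)-3-{[(tert-butyldiphenylsilyl)oxy]methyl}-5-Dr-pent-2-en-1-yl]oxiran-2-yl]acetate
Conditions: tBuPh2SiCl, imidazole, CH2Cl2, 0 °C to rt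
Reagents that add atoms: tert-butyl(chloro)diphenylsilane CC(C)(C)[Si](Cl)(c1ccccc1)c1ccccc1
Why: Standard silylation of the primary alcohol, which keeps the C25 oxygen from acting as a nucleophile, an acyl acceptor or a sulfonylation site in the next step.

Step 13
Reactants: 21 epoxy tert-butyl ester
Product: 24 (5R)-4-{[(tert-butyldiphenylsilyl)oxy]methyl}-5-[(2Z)-3-{[(tert-butyldiphenylsilyl)oxy]methyl}-5-Dr-pent-2-en-1-yl]furan-2(5H)-one, via hydroxy lactone 22 (not isolated), via tertiary mesylate 23 (not isolated)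
Conditions: BF3·OEt2 (0.3 equiv), CH2Cl2, −78 to −20 °C; then Et3N, MsCl, 0 °C to rt
Reagents that add atoms: none
Why: BF3 coordinates the epoxide oxygen, the carbonyl oxygen of the C19 tert-butyl ester attacks C16 from the face opposite the breaking C16–O bond, and the resulting 2-tert-butoxyoxolan-2-ylium ion loses 2-methylpropene to give the β-hydroxy γ-lactone 22; in the same flask Et3N ties up BF3, MsCl/Et3N (sulfene) mesylates the tertiary C17 hydroxyl, and E1cB loss of mesylate across C17–C18 gives the butenolide. The closest known reaction types are the acid-mediated lactonization of β,γ-epoxy acids and esters to β-hydroxy γ-butyrolactones, the participation of tert-butyl esters and carbonates in epoxide opening with loss of 2-methylpropene, and the MsCl/Et3N dehydration of β-hydroxy lactones. The five-membered lactone ring closes by formal 5-endo opening of the epoxide (oxygen to the distal epoxide carbon C16), the only alternative being the strained 4-exo closure at C17. The one new stereocenter, C16, is fixed by stereospecific inversion of the (16S)-epoxide carbon installed by the tartrate-controlled epoxidation and so comes out 16R, while the C17 carbinol center formed at the same time is erased by the elimination. The step needs C16–O rather than C17–O cleavage and elimination toward C18 only: the first is secured by ring size and by the electron-withdrawing CH2O and CH2C=O substituents that disfavor cationic character at C17, the second by the acidity of the C18 protons next to the lactone carbonyl, and the remote tri- and tetrasubstituted alkenes and the silyl ethers should not be engaged by catalytic BF3 at low temperature.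

Step 14
Reactants: 24 bis-silyl butenolide
Product: 25 16-epi-luffarin L
Conditions: HF·pyridine, THF–pyridine, 0 °C to rt
Reagents that add atoms: none
Why: Fluoride-mediated cleavage of both primary TBDPS ethers under buffered acidic conditions, which avoids base-induced epimerization at the butenolide γ-carbon C16.

## Compound list

1 | (−)-sclareol, (1R,2R,4aS,8aS)-1-[(3R)-3-hydroxy-3-methylpent-4-en-1-yl]-2,5,5,8a-tetramethyldecahydronaphthalen-2-ol | C[C@]12CCCC([C@@H]1CC[C@@](O)([C@@H]2CC[C@@](C)(O)C=C)C)(C)C | starting material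
2 | 4-[(1R,2R,4aS,8aS)-2-hydroxy-2,5,5,8a-tetramethyldecahydronaphthalen-1-yl]butan-2-one | C[C@]12CCCC([C@@H]1CC[C@@](O)([C@@H]2CCC(C)=O)C)(C)C | intermediate
3 | 4-Dr-butan-2-one (14,15-dinorlabd-8-en-13-one) | CC1=C(CCC(C)=O)[C@@]2(C)CCCC(C)(C)[C@@H]2CC1 | intermediate
4 | potassium 4-Dr-but-1-en-2-olate (not isolated) | CC1=C(CCC(=C)[O-])[C@@]2(C)CCCC(C)(C)[C@@H]2CC1.[K+] | intermediate
5 | 1-hydroxy-4-Dr-butan-2-one | CC1=C(CCC(=O)CO)[C@@]2(C)CCCC(C)(C)[C@@H]2CC1 | intermediate
6 | 1-[(tert-butyldiphenylsilyl)oxy]-4-Dr-butan-2-one | CC1=C(CCC(=O)CO[Si](c3ccccc3)(c3ccccc3)C(C)(C)C)[C@@]2(C)CCCC(C)(C)[C@@H]2CC1 | intermediate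
7 | (3-bromopropoxy)(tert-butyl)dimethylsilane | BrCCCO[Si](C)(C)C(C)(C)C | starting material
8 | triphenylphosphine | c1ccc(cc1)P(c1ccccc1)c1ccccc1 | starting material
9 | {3-[(tert-butyldimethylsilyl)oxy]propyl}triphenylphosphonium bromide | CC(C)(C)[Si](C)(C)OCCC[P+](c1ccccc1)(c1ccccc1)c1ccccc1.[Br-] | intermediate
10 | {3-[(tert-butyldimethylsilyl)oxy]propylidene}triphenylphosphorane (not isolated) | CC(C)(C)[Si](C)(C)OCCC=P(c1ccccc1)(c1ccccc1)c1ccccc1 | intermediate
11 | (Z)-1-[(tert-butyldimethylsilyl)oxy]-4-{[(tert-butyldiphenylsilyl)oxy]methyl}-6-Dr-hex-3-ene | CC1=C(CC/C(=C/CCO[Si](C)(C)C(C)(C)C)CO[Si](c3ccccc3)(c3ccccc3)C(C)(C)C)[C@@]2(C)CCCC(C)(C)[C@@H]2CC1 | intermediate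
12 | (Z)-4-{[(tert-butyldiphenylsilyl)oxy]methyl}-6-Dr-hex-3-en-1-ol | CC1=C(CC/C(=C/CCO)CO[Si](c3ccccc3)(c3ccccc3)C(C)(C)C)[C@@]2(C)CCCC(C)(C)[C@@H]2CC1 | intermediate
13 | methyl (triphenylphosphoranylidene)acetate | COC(=O)C=P(c1ccccc1)(c1ccccc1)c1ccccc1 | starting material
14 | tert-butyl bromoacetate | CC(C)(C)OC(=O)CBr | starting material
15 | (4-tert-butoxy-1-methoxy-1,4-dioxobutan-2-yl)triphenylphosphonium bromide (not isolated) | COC(=O)C(CC(=O)OC(C)(C)C)[P+](c1ccccc1)(c1ccccc1)c1ccccc1.[Br-] | intermediate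
16 | 4-tert-butyl 1-methyl 2-(triphenylphosphoranylidene)butanedioate | COC(=O)C(CC(=O)OC(C)(C)C)=P(c1ccccc1)(c1ccccc1)c1ccccc1 | intermediate
17 | (Z)-4-{[(tert-butyldiphenylsilyl)oxy]methyl}-6-Dr-hex-3-enal (not isolated) | CC1=C(CC/C(=C/CC=O)CO[Si](c3ccccc3)(c3ccccc3)C(C)(C)C)[C@@]2(C)CCCC(C)(C)[C@@H]2CC1 | intermediate
18 | 4-tert-butyl 1-methyl (2E)-2-[(3Z)-4-{[(tert-butyldiphenylsilyl)oxy]methyl}-6-Dr-hex-3-en-1-ylidene]butanedioate | CC1=C(CC/C(=C/C/C=C(\CC(=O)OC(C)(C)C)C(=O)OC)CO[Si](c3ccccc3)(c3ccccc3)C(C)(C)C)[C@@]2(C)CCCC(C)(C)[C@@H]2CC1 | intermediate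
19 | tert-butyl (3E,6Z)-7-{[(tert-butyldiphenylsilyl)oxy]methyl}-3-(hydroxymethyl)-9-Dr-nona-3,6-dienoate | CC1=C(CC/C(=C/C/C=C(\CC(=O)OC(C)(C)C)CO)CO[Si](c3ccccc3)(c3ccccc3)C(C)(C)C)[C@@]2(C)CCCC(C)(C)[C@@H]2CC1 | intermediate
20 | tert-butyl 2-[(2S,3S)-3-[(2Z)-3-{[(tert-butyldiphenylsilyl)oxy]methyl}-5-Dr-pent-2-en-1-yl]-2-(hydroxymethyl)oxiran-2-yl]acetate | CC1=C(CC/C(=C/C[C@@H]3O[C@@]3(CC(=O)OC(C)(C)C)CO)CO[Si](c4ccccc4)(c4ccccc4)C(C)(C)C)[C@@]2(C)CCCC(C)(C)[C@@H]2CC1 | intermediate
21 | tert-butyl 2-[(2S,3S)-2-{[(tert-butyldiphenylsilyl)oxy]methyl}-3-[(2Z)-3-{[(tert-butyldiphenylsilyl)oxy]methyl}-5-Dr-pent-2-en-1-yl]oxiran-2-yl]acetate | CC1=C(CC/C(=C/C[C@@H]3O[C@@]3(CC(=O)OC(C)(C)C)CO[Si](c4ccccc4)(c4ccccc4)C(C)(C)C)CO[Si](c4ccccc4)(c4ccccc4)C(C)(C)C)[C@@]2(C)CCCC(C)(C)[C@@H]2CC1 | intermediate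
22 | (4S,5R)-4-{[(tert-butyldiphenylsilyl)oxy]methyl}-5-[(2Z)-3-{[(tert-butyldiphenylsilyl)oxy]methyl}-5-Dr-pent-2-en-1-yl]-4-hydroxydihydrofuran-2(3H)-one (not isolated) | CC1=C(CC/C(=C/C[C@H]3OC(=O)C[C@]3(O)CO[Si](c4ccccc4)(c4ccccc4)C(C)(C)C)CO[Si](c4ccccc4)(c4ccccc4)C(C)(C)C)[C@@]2(C)CCCC(C)(C)[C@@H]2CC1 | intermediate
23 | (2R,3S)-3-{[(tert-butyldiphenylsilyl)oxy]methyl}-2-[(2Z)-3-{[(tert-butyldiphenylsilyl)oxy]methyl}-5-Dr-pent-2-en-1-yl]-5-oxotetrahydrofuran-3-yl methanesulfonate (not isolated) | CC1=C(CC/C(=C/C[C@H]3OC(=O)C[C@]3(OS(C)(=O)=O)CO[Si](c4ccccc4)(c4ccccc4)C(C)(C)C)CO[Si](c4ccccc4)(c4ccccc4)C(C)(C)C)[C@@]2(C)CCCC(C)(C)[C@@H]2CC1 | intermediate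
24 | (5R)-4-{[(tert-butyldiphenylsilyl)oxy]methyl}-5-[(2Z)-3-{[(tert-butyldiphenylsilyl)oxy]methyl}-5-Dr-pent-2-en-1-yl]furan-2(5H)-one | CC1=C(CC/C(=C/C[C@H]3OC(=O)C=C3CO[Si](c4ccccc4)(c4ccccc4)C(C)(C)C)CO[Si](c4ccccc4)(c4ccccc4)C(C)(C)C)[C@@]2(C)CCCC(C)(C)[C@@H]2CC1 | intermediate
25 | 16-epi-luffarin L, (5R)-4-(hydroxymethyl)-5-[(2Z)-3-(hydroxymethyl)-5-Dr-pent-2-en-1-yl]furan-2(5H)-one | CC1=C(CC/C(=C/C[C@H]2OC(=O)C=C2CO)CO)[C@@]2(C)CCCC(C)(C)[C@@H]2CC1 | target

## Step count and risks

Total step count: 14 (12 in the main line, plus steps 5 and 8 for reagents 9 and 16).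
Longest linear sequence: 12 steps (steps 1–4, 6, 7, 9–14, from sclareol).

The three steps most likely to fail:

**Step 13 (key step).** What may go wrong: C–O cleavage at the tertiary epoxide carbon C17 (four-ring closure with retention at C16, hydride shift to a C16 ketone, or fluoride capture) outruns five-ring closure at C16, or a silyl ether is lost to the Lewis acid. The fallback sets out from 19 and comes back at 24; it closes the same O–C16 bond on the alkene instead of the epoxide. Alcohol 19 would be silylated (tBuPh2SiCl, imidazole) to tert-butyl (3E,6Z)-3,7-bis{[(tert-butyldiphenylsilyl)oxy]methyl}-9-Dr-nona-3,6-dienoate F1. The tert-butyl ester would be cleaved (Me3SiOTf, 2,6-lutidine, then aqueous work-up) to (3E,6Z)-3,7-bis{[(tert-butyldiphenylsilyl)oxy]methyl}-9-Dr-nona-3,6-dienoic acid F2. Treatment of F2 with PhSeCl (CH2Cl2, −78 °C) should add selenium to C16=C17, and the carboxylate should open the seleniranium ion at C16 in the five-ring mode to give (4S,5R)-4-{[(tert-butyldiphenylsilyl)oxy]methyl}-5-[(2Z)-3-{[(tert-butyldiphenylsilyl)oxy]methyl}-5-Dr-pent-2-en-1-yl]-4-(phenylselanyl)dihydrofuran-2(3H)-one F3. Oxidation (H2O2, pyridine, 0 °C) and syn-elimination of the selenoxide toward C18 would give 24. This selenolactonization–selenoxide elimination is a known butenolide synthesis from β,γ-unsaturated acids and involves no cationic character at C17. Its price is that the C16 configuration is no longer relayed from an epoxide: with PhSeCl both C16 epimers must be expected and 24 would have to be separated from its epimer, unless an enantiopure selenium electrophile is used to bias the face of attack.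

**Step 6.** What may go wrong: poor geometric selectivity in oxaphosphetane formation, or enolization of the α-silyloxy ketone by the basic ylide. The fallback sets out from 5 and comes back at 18; it fixes the alkene geometry with a temporary six-membered lactone instead of a Wittig reaction. Ketone 5 would be methylenated (Ph3PCH3Br, KOtBu, THF) to 2-(2-Dr-ethyl)prop-2-en-1-ol F4 and esterified with but-3-enoic acid (DCC, cat. DMAP, 0 °C) to 2-(2-Dr-ethyl)prop-2-en-1-yl but-3-enoate F5. Ring-closing metathesis with the second-generation Grubbs catalyst (H2IMes)(PCy3)Cl2Ru=CHPh (CH2Cl2, reflux) would give 5-(2-Dr-ethyl)-3,6-dihydro-2H-pyran-2-one F6, in which the ring forces C24 and C15 to be cis on C13=C14. Reduction (iBu2AlH, −78 °C) would give the lactol 5-(2-Dr-ethyl)-3,6-dihydro-2H-pyran-2-ol F7. Wittig reaction of its open hydroxy aldehyde form with ylide 16 (toluene, 60 °C) would give 4-tert-butyl 1-methyl (2E)-2-[(3Z)-4-(hydroxymethyl)-6-Dr-hex-3-en-1-ylidene]butanedioate F8, and silylation (tBuPh2SiCl, imidazole) would give 18. Steps 6, 7 and 9 are bypassed.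

**Step 9.** What may go wrong: migration of the C13=C14 double bond into conjugation with the aldehyde, with scrambling of its geometry, before the hindered ylide traps it. The fallback sets out from 6 (and reagent 16) and comes back at 18; it makes C16=C17 by olefin metathesis so that no enolizable aldehyde is formed. Ketone 6 would be olefinated with the ylide from but-3-enyltriphenylphosphonium bromide (KN(SiMe3)2, THF, −78 °C to rt) to tert-butyl{[(2Z)-2-(2-Dr-ethyl)hexa-2,5-dien-1-yl]oxy}diphenylsilane F9. Ylide 16 and paraformaldehyde (THF, 60 °C) would give 4-tert-butyl 1-methyl 2-methylidenebutanedioate F10. Cross-metathesis of the terminal alkene of F9 with F10, using the second-generation Hoveyda–Grubbs catalyst (H2IMes)Cl2Ru=CH(C6H4-2-OiPr) (CH2Cl2, 40 °C), should give 18 as the thermodynamically preferred E isomer with loss of ethene.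

## Further compounds

F1 | step 13 | tert-butyl (3E,6Z)-3,7-bis{[(tert-butyldiphenylsilyl)oxy]methyl}-9-Dr-nona-3,6-dienoate | CC1=C(CC/C(=C/C/C=C(\CC(=O)OC(C)(C)C)CO[Si](c3ccccc3)(c3ccccc3)C(C)(C)C)CO[Si](c3ccccc3)(c3ccccc3)C(C)(C)C)[C@@]2(C)CCCC(C)(C)[C@@H]2CC1
F2 | step 13 | (3E,6Z)-3,7-bis{[(tert-butyldiphenylsilyl)oxy]methyl}-9-Dr-nona-3,6-dienoic acid | CC1=C(CC/C(=C/C/C=C(\CC(=O)O)CO[Si](c3ccccc3)(c3ccccc3)C(C)(C)C)CO[Si](c3ccccc3)(c3ccccc3)C(C)(C)C)[C@@]2(C)CCCC(C)(C)[C@@H]2CC1
F3 | step 13 | (4S,5R)-4-{[(tert-butyldiphenylsilyl)oxy]methyl}-5-[(2Z)-3-{[(tert-butyldiphenylsilyl)oxy]methyl}-5-Dr-pent-2-en-1-yl]-4-(phenylselanyl)dihydrofuran-2(3H)-one | CC1=C(CC/C(=C/C[C@H]3OC(=O)C[C@]3([Se]c4ccccc4)CO[Si](c4ccccc4)(c4ccccc4)C(C)(C)C)CO[Si](c4ccccc4)(c4ccccc4)C(C)(C)C)[C@@]2(C)CCCC(C)(C)[C@@H]2CC1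
F4 | step 6 | 2-(2-Dr-ethyl)prop-2-en-1-ol | CC1=C(CCC(=C)CO)[C@@]2(C)CCCC(C)(C)[C@@H]2CC1
F5 | step 6 | 2-(2-Dr-ethyl)prop-2-en-1-yl but-3-enoate | CC1=C(CCC(=C)COC(=O)CC=C)[C@@]2(C)CCCC(C)(C)[C@@H]2CC1
F6 | step 6 | 5-(2-Dr-ethyl)-3,6-dihydro-2H-pyran-2-one | CC1=C(CCC3=CCC(=O)OC3)[C@@]2(C)CCCC(C)(C)[C@@H]2CC1
F7 | step 6 | 5-(2-Dr-ethyl)-3,6-dihydro-2H-pyran-2-ol | CC1=C(CCC3=CCC(O)OC3)[C@@]2(C)CCCC(C)(C)[C@@H]2CC1
F8 | step 6 | 4-tert-butyl 1-methyl (2E)-2-[(3Z)-4-(hydroxymethyl)-6-Dr-hex-3-en-1-ylidene]butanedioate | CC1=C(CC/C(=C/C/C=C(\CC(=O)OC(C)(C)C)C(=O)OC)CO)[C@@]2(C)CCCC(C)(C)[C@@H]2CC1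
F9 | step 9 | tert-butyl{[(2Z)-2-(2-Dr-ethyl)hexa-2,5-dien-1-yl]oxy}diphenylsilane | CC1=C(CC/C(=C/CC=C)CO[Si](c3ccccc3)(c3ccccc3)C(C)(C)C)[C@@]2(C)CCCC(C)(C)[C@@H]2CC1
F10 | step 9 | 4-tert-butyl 1-methyl 2-methylidenebutanedioate | C=C(CC(=O)OC(C)(C)C)C(=O)OC
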